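**Plan**
- Retrosynthetic cuts: in the acid-bearing ring C the C1–C6 and C2–C3 bonds (2-pyrone plus alkyne, CO2 lost); then the two depside C(=O)–O bonds; on ring A the C5 oxygen and the carboxyl carbon.
- Enabling feature: ring C carries its acylated oxygen on C4, its methyl on C6 and hydrogens on C3 and C5. This is the C3–C6 part of an O-acylated 4-hydroxy-6-methyl-2-pyrone, so only C1 (with CO2H) and C2 (with OH) are missing, and they come from a 3-methoxypropiolate.
- Forward order: ring A acid from orcylaldehyde (benzylation, Dakin oxidation, O-methylation, formylation, oxidation); ester to O4 of a second orcylaldehyde (ring B); benzylation and oxidation to the A–B acid; O-acylation of triacetic acid lactone.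
- Ring C is formed last by cycloaddition and CO2 loss, followed by one global Lewis-acid deprotection.
- Stereochemistry: the target has no stereogenic element; the two bridgehead centres of the cycloadduct are transient and vanish on aromatisation.

Key step: step 12

Remark: because the target is achiral, "single enantiomer" is taken to mean the one compound drawn; intermediate 22 is racemic and is written without configuration.

**Route**

Step 1
Reactants: 1 2,4-dihydroxy-6-methylbenzaldehyde (orcylaldehyde)
Product: 2 2,4-bis(benzyloxy)-6-methylbenzaldehyde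
Conditions: BnBr (2.5 equiv), K2CO3, DMF, 60 °C
Reagents that add atoms: benzyl bromide, BrCc1ccccc1
Why: Williamson etherification; carbonate in warm DMF with excess benzyl bromide alkylates both the free 4-hydroxyl and the hydrogen-bonded 2-hydroxyl.

Step 2
Reactants: 2 2,4-bis(benzyloxy)-6-methylbenzaldehyde
Product: 4 2,4-bis(benzyloxy)-6-methylphenol, via aryl formate 3 (not isolated)
Conditions: mCPBA, CH2Cl2, 0 °C to rt; aq NaHCO3 wash; then K2CO3 (cat.), MeOH, rt
Reagents that add atoms: 3-chloroperoxybenzoic acid, OOC(=O)c1cccc(Cl)c1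
Why: Baeyer–Villiger (Dakin-type) oxidation in which the electron-rich, di-ortho-substituted aryl group migrates in preference to hydride, and the aryl formate is then cleaved by mild methanolysis that leaves the benzyl ethers alone.

Step 3
Reactants: 4 2,4-bis(benzyloxy)-6-methylphenol
Product: 5 1,5-bis(benzyloxy)-2-methoxy-3-methylbenzene
Conditions: MeI, K2CO3, acetone, reflux
Reagents that add atoms: iodomethane, CI
Why: Williamson O-methylation of a hindered but unchelated phenol, which installs the methoxy group that becomes the ring A C5 methyl ether.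

Step 4
Reactants: 5 1,5-bis(benzyloxy)-2-methoxy-3-methylbenzene
Product: 7 4,6-bis(benzyloxy)-3-methoxy-2-methylbenzaldehyde, via iminium salt 6 (not isolated)
Conditions: POCl3, DMF, 0 to 70 °C; then ice–water
Reagents that add atoms: N,N-dimethylformamide, CN(C)C=O; water, O
Why: Vilsmeier–Haack formylation, in which the bulky chloroiminium electrophile should attack the position para to one benzyloxy group and ortho to the other (next to the methyl) and not the site flanked by both benzyloxy groups, as in the formylation of orcinol diethers.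

Step 5
Reactants: 7 4,6-bis(benzyloxy)-3-methoxy-2-methylbenzaldehyde
Product: 8 4,6-bis(benzyloxy)-3-methoxy-2-methylbenzoic acid (ring A acid)
Conditions: NaClO2, NaH2PO4, 2-methyl-2-butene, t-BuOH/THF/H2O, rt
Reagents that add atoms: sodium chlorite, [Na+].[O-]Cl=O
Why: Pinnick oxidation converts the hindered aldehyde to the acid under buffered conditions, with the alkene scavenger removing hypochlorous acid before it can chlorinate the electron-rich ring.

Step 6
Reactants: 8 4,6-bis(benzyloxy)-3-methoxy-2-methylbenzoic acid; 1 2,4-dihydroxy-6-methylbenzaldehyde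
Product: 10 4-formyl-3-hydroxy-5-methylphenyl 4,6-bis(benzyloxy)-3-methoxy-2-methylbenzoate, via acid chloride 9 (not isolated)
Conditions: (COCl)2, DMF (cat.), CH2Cl2, 0 °C to rt, evaporate; then 1 (1.0 equiv), Et3N, CH2Cl2, −20 to 0 °C
Reagents that add atoms: none
Why: Acyl chloride esterification of a phenol; the 4-hydroxyl of 1 is the more acidic and unchelated one while the 2-hydroxyl is held in a hydrogen bond to the formyl group, so monoacylation should occur at O4.

Step 7
Reactants: 10 4-formyl-3-hydroxy-5-methylphenyl 4,6-bis(benzyloxy)-3-methoxy-2-methylbenzoate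
Product: 11 3-(benzyloxy)-4-formyl-5-methylphenyl 4,6-bis(benzyloxy)-3-methoxy-2-methylbenzoate
Conditions: BnBr, K2CO3, DMF, rt
Reagents that add atoms: benzyl bromide, BrCc1ccccc1
Why: Williamson benzylation of the remaining chelated phenol at room temperature, where the sterically shielded di-ortho-substituted aryl benzoate should resist cleavage or acyl transfer.

Step 8
Reactants: 11 3-(benzyloxy)-4-formyl-5-methylphenyl 4,6-bis(benzyloxy)-3-methoxy-2-methylbenzoate
Product: 12 2-(benzyloxy)-4-{[4,6-bis(benzyloxy)-3-methoxy-2-methylbenzoyl]oxy}-6-methylbenzoic acid (A–B acid)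
Conditions: NaClO2, NaH2PO4, 2-methyl-2-butene, t-BuOH/THF/H2O, rt
Reagents that add atoms: sodium chlorite, [Na+].[O-]Cl=O
Why: Pinnick oxidation is close to neutral and should leave the depside ester and the benzyl ethers intact.

Step 9
Reactants: 12 2-(benzyloxy)-4-{[4,6-bis(benzyloxy)-3-methoxy-2-methylbenzoyl]oxy}-6-methylbenzoic acid; 13 4-hydroxy-6-methyl-2-pyrone (triacetic acid lactone)
Product: 15 6-methyl-2-oxo-2H-pyran-4-yl 2-(benzyloxy)-4-{[4,6-bis(benzyloxy)-3-methoxy-2-methylbenzoyl]oxy}-6-methylbenzoate, via acid chloride 14 (not isolated)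
Conditions: (COCl)2, DMF (cat.), CH2Cl2, 0 °C to rt, evaporate; then 13, Et3N, CH2Cl2, 0 °C; non-aqueous work-up
Reagents that add atoms: none
Why: O-acylation of the vinylogous acid 13 by an acyl chloride with triethylamine at 0 °C is the kinetic pathway, and nucleophilic catalysts (DMAP, cyanide) that would trigger migration of the acyl group from O4 to C3 are left out.

Step 10
Reactants: 16 2-chloro-1,1-dimethoxyethane (chloroacetaldehyde dimethyl acetal)
Product: 18 methoxyethyne (methoxyacetylene), via sodium methoxyacetylide 17 (not isolated)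
Conditions: NaNH2 (3 equiv), liq. NH3, −33 °C; then cold aq NaCl, distil into a cold trap (kept as a cold THF solution)
Reagents that add atoms: none
Why: Base-induced double elimination (loss of methanol and of hydrogen chloride) from the chloroacetal gives the acetylide, which is protonated on aqueous quench, and the volatile ynol ether is distilled out.

Step 11
Reactants: 18 methoxyethyne; 19 benzyl chloroformate
Product: 21 benzyl 3-methoxyprop-2-ynoate (benzyl 3-methoxypropiolate), via lithium methoxyacetylide 20 (not isolated)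
Conditions: n-BuLi, THF, −78 °C; then cannulation into 19 (1.5 equiv), THF, −78 °C
Reagents that add atoms: none
Why: Deprotonation of the terminal ynol ether and C-acylation of the lithium acetylide by a chloroformate is the usual access to 3-alkoxypropiolates, with inverse addition to excess chloroformate suppressing a second addition.

Step 12
Reactants: 15 6-methyl-2-oxo-2H-pyran-4-yl 2-(benzyloxy)-4-{[4,6-bis(benzyloxy)-3-methoxy-2-methylbenzoyl]oxy}-6-methylbenzoate; 21 benzyl 3-methoxyprop-2-ynoate
Product: 23 benzyl 4-{[2-(benzyloxy)-4-{[4,6-bis(benzyloxy)-3-methoxy-2-methylbenzoyl]oxy}-6-methylbenzoyl]oxy}-2-methoxy-6-methylbenzoate, via bicyclic lactone 22 (not isolated)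
Conditions: 21 (4 equiv), BHT (cat.), PhCl, 160 °C, sealed tube, base- and acid-free glassware
Reagents that add atoms: none
Why: The pyrone diene (C3=C4–C5=C6) should add the alkyne thermally in a [4+2] sense to give the 2-oxabicyclo[2.2.2]octadienone 22, which loses carbon dioxide by retro-[4+2] at the same temperature to leave the benzene ring. The closest known reaction type is the Diels–Alder/decarboxylation benzannulation of 4-oxygenated 6-methyl-2-pyrones with propiolates and acetylenedicarboxylates; the present pairing with an alkoxy-substituted propiolate is a new combination within that class. The six-membered carbocycle closes by an intermolecular, suprafacial, asynchronous cycloaddition that forms the ring C C2–C3 and C1–C6 bonds in one event, not by cyclisation of a chain. The two bridgehead centres of 22 are formed as a racemate and are destroyed on aromatisation, so no stereocentre needs control. The step needs one regiochemistry: the methoxy-bearing alkyne carbon (the electrophilic beta carbon of the alkynoate) must bond to pyrone C3 (the nucleophilic terminus, alpha to the lactone carbonyl and beta to the 4-acyloxy oxygen), and the ester-bearing carbon (the nucleophilic end of the ynol ether) to the electrophilic C6, so both frontier-orbital pairings point the same way. Chemoselectivity rests on the absence of any catalyst that could shift the depside acyl group from O4 to C3, and on the methoxy group, which has no beta hydrogen and so cannot undergo retro-ene fragmentation to a ketene.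

Step 13
Reactants: 23 benzyl 4-{[2-(benzyloxy)-4-{[4,6-bis(benzyloxy)-3-methoxy-2-methylbenzoyl]oxy}-6-methylbenzoyl]oxy}-2-methoxy-6-methylbenzoate
Product: 24 4-{[4-{[4,6-dihydroxy-3-methoxy-2-methylbenzoyl]oxy}-2-hydroxy-6-methylbenzoyl]oxy}-2-hydroxy-6-methylbenzoic acid (CNP0327242.0)
Conditions: BCl3 (ca. 10 equiv), pentamethylbenzene (ca. 8 equiv), CH2Cl2, −78 to 0 °C; then H2O
Reagents that add atoms: none
Why: Lewis-acid ether cleavage: boron trichloride removes the three benzyl ethers and the benzyl ester (the benzyl cations being trapped by pentamethylbenzene) and cleaves the ring C methyl ether through a six-membered boron chelate with the neighbouring carbonyl, whereas the ring A methoxy has no ortho carbonyl and should persist at or below 0 °C.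

**Compound list**
1 | 2,4-dihydroxy-6-methylbenzaldehyde (orcylaldehyde) | Cc1cc(O)cc(O)c1C=O | starting material
2 | 2,4-bis(benzyloxy)-6-methylbenzaldehyde | Cc1cc(OCc2ccccc2)cc(OCc2ccccc2)c1C=O | intermediate
3 | 2,4-bis(benzyloxy)-6-methylphenyl formate | Cc1cc(OCc2ccccc2)cc(OCc2ccccc2)c1OC=O | intermediate (not isolated)
4 | 2,4-bis(benzyloxy)-6-methylphenol | Cc1cc(OCc2ccccc2)cc(OCc2ccccc2)c1O | intermediate
5 | 1,5-bis(benzyloxy)-2-methoxy-3-methylbenzene | COc1c(C)cc(OCc2ccccc2)cc1OCc1ccccc1 | intermediate
6 | N-{[4,6-bis(benzyloxy)-3-methoxy-2-methylphenyl]methylidene}-N-methylmethanaminium chloride | COc1c(OCc2ccccc2)cc(OCc2ccccc2)c(C=[N+](C)C)c1C.[Cl-] | intermediate (not isolated)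
7 | 4,6-bis(benzyloxy)-3-methoxy-2-methylbenzaldehyde | COc1c(OCc2ccccc2)cc(OCc2ccccc2)c(C=O)c1C | intermediate
8 | 4,6-bis(benzyloxy)-3-methoxy-2-methylbenzoic acid | COc1c(OCc2ccccc2)cc(OCc2ccccc2)c(C(=O)O)c1C | intermediate
9 | 4,6-bis(benzyloxy)-3-methoxy-2-methylbenzoyl chloride | COc1c(OCc2ccccc2)cc(OCc2ccccc2)c(C(=O)Cl)c1C | intermediate (not isolated)
10 | 4-formyl-3-hydroxy-5-methylphenyl 4,6-bis(benzyloxy)-3-methoxy-2-methylbenzoate | COc1c(OCc2ccccc2)cc(OCc2ccccc2)c(C(=O)Oc2cc(C)c(C=O)c(O)c2)c1C | intermediate
11 | 3-(benzyloxy)-4-formyl-5-methylphenyl 4,6-bis(benzyloxy)-3-methoxy-2-methylbenzoate | COc1c(OCc2ccccc2)cc(OCc2ccccc2)c(C(=O)Oc2cc(C)c(C=O)c(OCc3ccccc3)c2)c1C | intermediate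
12 | 2-(benzyloxy)-4-{[4,6-bis(benzyloxy)-3-methoxy-2-methylbenzoyl]oxy}-6-methylbenzoic acid | COc1c(OCc2ccccc2)cc(OCc2ccccc2)c(C(=O)Oc2cc(C)c(C(=O)O)c(OCc3ccccc3)c2)c1C | intermediate
13 | 4-hydroxy-6-methyl-2-pyrone (triacetic acid lactone) | Cc1cc(O)cc(=O)o1 | starting material
14 | 2-(benzyloxy)-4-{[4,6-bis(benzyloxy)-3-methoxy-2-methylbenzoyl]oxy}-6-methylbenzoyl chloride | COc1c(OCc2ccccc2)cc(OCc2ccccc2)c(C(=O)Oc2cc(C)c(C(=O)Cl)c(OCc3ccccc3)c2)c1C | intermediate (not isolated)
15 | 6-methyl-2-oxo-2H-pyran-4-yl 2-(benzyloxy)-4-{[4,6-bis(benzyloxy)-3-methoxy-2-methylbenzoyl]oxy}-6-methylbenzoate | COc1c(OCc2ccccc2)cc(OCc2ccccc2)c(C(=O)Oc2cc(C)c(C(=O)Oc3cc(C)oc(=O)c3)c(OCc3ccccc3)c2)c1C | intermediate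
16 | 2-chloro-1,1-dimethoxyethane | COC(CCl)OC | starting material
17 | sodium methoxyacetylide | COC#C[Na] | intermediate (not isolated)
18 | methoxyethyne | COC#C | intermediate
19 | benzyl chloroformate | O=C(Cl)OCc1ccccc1 | starting material
20 | lithium methoxyacetylide | COC#C[Li] | intermediate (not isolated)
21 | benzyl 3-methoxyprop-2-ynoate | COC#CC(=O)OCc1ccccc1 | intermediate
22 | benzyl 8-{[2-(benzyloxy)-4-{[4,6-bis(benzyloxy)-3-methoxy-2-methylbenzoyl]oxy}-6-methylbenzoyl]oxy}-5-methoxy-1-methyl-3-oxo-2-oxabicyclo[2.2.2]octa-5,7-diene-6-carboxylate (racemic) | COc1c(OCc2ccccc2)cc(OCc2ccccc2)c(C(=O)Oc2cc(C)c(C(=O)OC3=CC4(C)OC(=O)C3C(OC)=C4C(=O)OCc5ccccc5)c(OCc3ccccc3)c2)c1C | intermediate (not isolated)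
23 | benzyl 4-{[2-(benzyloxy)-4-{[4,6-bis(benzyloxy)-3-methoxy-2-methylbenzoyl]oxy}-6-methylbenzoyl]oxy}-2-methoxy-6-methylbenzoate | COc1c(OCc2ccccc2)cc(OCc2ccccc2)c(C(=O)Oc2cc(C)c(C(=O)Oc3cc(C)c(C(=O)OCc4ccccc4)c(OC)c3)c(OCc3ccccc3)c2)c1C | intermediate
24 | 4-{[4-{[4,6-dihydroxy-3-methoxy-2-methylbenzoyl]oxy}-2-hydroxy-6-methylbenzoyl]oxy}-2-hydroxy-6-methylbenzoic acid | COc1c(O)cc(O)c(C(=O)Oc2cc(C)c(C(=O)Oc3cc(C)c(C(=O)O)c(O)c3)c(O)c2)c1C | target

**Step count**
Total steps: 13. Longest linear sequence: 11 (steps 1–9, 12, 13); the alkyne branch (steps 10–11) joins at step 12.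

**Steps most likely to fail**

Step 12. The cycloaddition may be too slow between two only moderately activated partners, so that thermal polymerisation of the alkyne, transfer of the depside acyl group from O4 to C3 of the pyrone, or addition in the reverse orientation competes. The fallback sets out from 12 and builds ring C by classical depside esterification instead of cycloaddition. Orsellinic acid (commercial) is esterified with benzyl bromide and KHCO3 in DMF to benzyl 2,4-dihydroxy-6-methylbenzoate F1. Acid chloride 14, made from 12 as in the first stage of step 9, is added to F1 with Et3N in CH2Cl2 at low temperature; the chelated 2-hydroxyl stays free and O4 is acylated, which should give benzyl 4-{[2-(benzyloxy)-4-{[4,6-bis(benzyloxy)-3-methoxy-2-methylbenzoyl]oxy}-6-methylbenzoyl]oxy}-2-hydroxy-6-methylbenzoate F2. Hydrogenolysis (H2, Pd/C, EtOAc/THF) removes all four benzyl groups and the route comes back at 24.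

Step 13. The Lewis acid may over-demethylate by chelating between the ring A methoxy and the neighbouring borylated oxygen, may leave the benzyl ester partly intact, or may allow C-benzylation of the phenolic rings. The fallback sets out from 23 and separates the two tasks. Hydrogenolysis (H2, Pd/C, EtOAc/THF) first removes every benzyl group and should give 4-{[4-{[4,6-dihydroxy-3-methoxy-2-methylbenzoyl]oxy}-2-hydroxy-6-methylbenzoyl]oxy}-2-methoxy-6-methylbenzoic acid F3. Magnesium iodide etherate (THF/toluene, warm) then cleaves only the methyl ether that can chelate magnesium with an ortho carbonyl, and the route comes back at 24.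

Step 9. Acylation of the pyrone by the hindered acid chloride may stall, or the vinylogous anhydride may rearrange (acyl shift to C3) or be cleaved during isolation. The fallback sets out from 13 and puts the A–B acyl group on after ring C is made. Acetylation (Ac2O, pyridine) gives 6-methyl-2-oxo-2H-pyran-4-yl acetate F4. Heating F4 with 21 under the step 12 conditions passes through benzyl 8-acetoxy-5-methoxy-1-methyl-3-oxo-2-oxabicyclo[2.2.2]octa-5,7-diene-6-carboxylate F5 (not isolated) to benzyl 4-acetoxy-2-methoxy-6-methylbenzoate F6. Brief methanolysis (K2CO3, MeOH, 0 °C) frees the phenol benzyl 4-hydroxy-2-methoxy-6-methylbenzoate F7 while the hindered benzyl ester stays. Acylation of F7 with acid chloride 14 (from 12; Et3N, CH2Cl2) brings the route back at 23.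

**Further compounds**
F1 | step 12 | benzyl 2,4-dihydroxy-6-methylbenzoate (benzyl orsellinate) | Cc1cc(O)cc(O)c1C(=O)OCc1ccccc1
F2 | step 12 | benzyl 4-{[2-(benzyloxy)-4-{[4,6-bis(benzyloxy)-3-methoxy-2-methylbenzoyl]oxy}-6-methylbenzoyl]oxy}-2-hydroxy-6-methylbenzoate | COc1c(OCc2ccccc2)cc(OCc2ccccc2)c(C(=O)Oc2cc(C)c(C(=O)Oc3cc(C)c(C(=O)OCc4ccccc4)c(O)c3)c(OCc3ccccc3)c2)c1C
F3 | step 13 | 4-{[4-{[4,6-dihydroxy-3-methoxy-2-methylbenzoyl]oxy}-2-hydroxy-6-methylbenzoyl]oxy}-2-methoxy-6-methylbenzoic acid | COc1c(O)cc(O)c(C(=O)Oc2cc(C)c(C(=O)Oc3cc(C)c(C(=O)O)c(OC)c3)c(O)c2)c1C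
F4 | step 9 | 6-methyl-2-oxo-2H-pyran-4-yl acetate | CC(=O)Oc1cc(C)oc(=O)c1
F5 | step 9 | benzyl 8-acetoxy-5-methoxy-1-methyl-3-oxo-2-oxabicyclo[2.2.2]octa-5,7-diene-6-carboxylate (racemic) | CC(=O)OC1=CC2(C)OC(=O)C1C(OC)=C2C(=O)OCc3ccccc3
F6 | step 9 | benzyl 4-acetoxy-2-methoxy-6-methylbenzoate | CC(=O)Oc1cc(C)c(C(=O)OCc2ccccc2)c(OC)c1
F7 | step 9 | benzyl 4-hydroxy-2-methoxy-6-methylbenzoate | COc1cc(O)cc(C)c1C(=O)OCc1ccccc1
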